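At early times the south-west flask makes product in a nearly straight line. Gas dissolves into nucleophile, nucleophile attacks electrophile, and each product frees acid, which takes up a second nucleophile.

in all of them: gas 4.5 mM (held)

|  | electrophile | remark | time |
|---|---|---|---|
| south-west | 14 mM | run made earlier |  |
| blue | 13 mM |  | 30 h |
| green | 40 mM |  | 30 h |
| red | 50 mM |  | 30 h |
| grey | 6.0 mM |  | 30 h |
| violet | 20 mM |  | 30 h |
| teal | 4.0 mM |  | 30 h |

- south-west (time / h: product / %): 2.00: 3.9; 4.00: 5.5; 6.00: 7.2; 8.00: 11.4; 10.0: 14.4

(standard deviation of a reading: 1 percentage point)

- at the start none of nucleophile is dissolved
- the analysis behind the earlier runs scatters by 1 percentage point, standard deviation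
- reactions considered so far: nucleophile + acid set free <-> protonated nucleophile; electrophile + nucleophile <-> acid set free + product; gas <-> nucleophile

* all flasks from highest to lowest amount of product, in percent of the electrophile charged, at 30 h (blue / green / red / grey / violet / teal)
* the amount of product, in percent of the electrophile charged of the flask you put first, at 30 h
* the amount of product, in percent of the electrophile charged of the flask you put last, at 30 h

I carry one quantity, the pace: product formed per hour in millimolar, read as a mean from the last reading of the south-west run, 0.202 mM/h. It is a reading and carries the scatter of 1 percentage point.

Suppose first that the crossing of gas into solution is the rate-limiting step, so that the pace holds at any charge. Then 30 h gives 6.06 mM of product, which is 12.1% of red's charge. But teal holds 4.0 mM, less than that amount, so this end fails for teal, whose ceiling is its charge.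

Now take the other end, first order in electrophile. The same reading gives 0.0155 /h, so at this end the share at 30 h is 37.3% whatever the charge. The objection is that a rich flask should draw its nucleophile lower, so I doubt that the shares are equal.

One run cannot place the flasks between these ends, so I join them by the geometric mean, a convention and no mechanism. Red lands at 21.2%, and teal, with its ceiling, at 61.1%. Grey, with 6.0 mM, also stands below the amount the pace gives, so this join ties it with teal. The objection puts teal first, since it holds less electrophile. Beyond that tie the joined share falls with charge, so I rank the flasks by rising charge.

The forecast gives teal > grey > blue > violet > green > red, with 60% on top (range 36% to 95%) and 16% at the bottom (range 11% to 31%). Its ground is that “percent conversion falls as electrophile rises”. We share the order, and on red my number stands higher.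

The flasks give teal > grey > blue > violet > green > red, with teal at 60.8% and red at 22.2%, above the forecast's red. At 30.0 h red holds 0.950 mM of nucleophile and teal 3.83 mM. Red's mean pace over that time is 0.369 mM/h, which is 1.83 times the south-west pace. Blue's over the same time is 0.205 mM/h, less than red's, so at 30 h the pace is not flat from blue's charge to red's.

    nucleophile + acid set free ⇌ protonated nucleophile, settled at all times (K = 5.70 × 10⁵ /M)
    electrophile + nucleophile ⇌ acid set free + product (K = 14.0, k = 10.0 /M/h)
    gas ⇌ nucleophile, rate k3*(csat - [nucleophile]) (kL = 0.210 /h)

Take the red flask charged instead with 12 mM of electrophile, close to the south-west charge: the pace gives 50.5% at 30.0 h. The computed result is 48.5%.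

The readings are simulated from invented constants; noise was put on by code.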